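**Remark on the chemistry.** Drimane numbering is used: C11 sits on C9, C12 is the methyl on C8, and primed numbers denote the six-membered carbocycle that becomes the quinone (C1' bonded to C11). The natural (+)-enantiomer of sclareolide is assumed; its C5, C9, C10 and C8-methyl configuration is that of the target series.

## Analysis of the target

The target is a drimane sesquiterpene (trans-fused rings A and B) joined through C11 to a 2-methoxy-1,4-benzoquinone; C9=C11 is a tetrasubstituted alkene whose C11 carries chlorine and the quinone. There are three stereocentres: C5 (H α) and C10 (methyl β) define the trans-decalin, and C8 carries a β-methyl group (8αH), syn to the C10 methyl and therefore axial. The alkene is E: chlorine lies on the C8 side and the quinone on the side of the quaternary C10. The quinone is sensitive to nucleophiles, bases and reductants, and the vinylic chloride limits what can be done after it is in place, so the quinone has to be released last from an oxidisable arene. The hard points are the geometry of a fully substituted alkene whose two C11 substituents differ little in size, the axial C8 methyl, and the hindered, neopentyl-like C11. The strategy rests on two features of the structure. A quinone with oxygen at C2', C3' and C5' and the chain at C1' is the oxidation product of a 2-alkyl-4,6-dimethoxyphenol, which is what a (2-methoxyvinyl)(methoxy)carbene chromium complex, one of its CO ligands and a terminal alkyne assemble; in addition, C5, C8 with its β-methyl, C9, C10 and the C9–C11–C1' chain are all present in (+)-sclareolide 1, whose lactone carbonyl carbon becomes C1'.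

## Retrosynthetic reasoning

**Quinone to arene.** Target 20 is traced to trimethoxyarene 19 without cutting a skeletal bond. The para-related methoxy groups at C2' and C5' are the latent carbonyls and the C3' methoxy group is kept. This keeps every earlier step free of a quinone; the forward reaction only has to oxidise the most electron-rich part of 19 under cold, brief conditions.

**C11–Cl.** The C–Cl bond of 19 is cut to an aryl-stabilised vinyl cation, which comes from enol triflate 18 and hence from ketone 16. The cut is made here because the cation is linear at C11 and its empty orbital lies in the C8–C9–C10 plane. The two in-plane approaches differ: one passes the equatorial C8–H, the other passes C1 and the quaternary C10. The geometry is therefore set by the substrate and does not depend on the geometry of 18. The forward step must ionise 18 and deliver the halide from the C8 side.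

**C11 oxygen and C8 hydrogen.** Ketone 16 is traced to 15 by removing the benzylic carbonyl. Compound 15 comes from the exocyclic alkene 14 by adding hydrogen across C8=C12, and 14 from tertiary alcohol 13 by loss of water. A tetrasubstituted 8-ene is deliberately avoided: making it needs a C8 cation, which the activated C6' position of the arene would capture, and reducing it from one face is difficult. The exocyclic alkene is hydrogenated from the α face, away from the axial C10 methyl, which restores at C8 the configuration it had in 1.

**The arene ring.** Compound 13 is the methyl ether of phenol 12. Phenol 12 is cut at C1'–C2', C2'–C3' and C5'–C6' into alkyne 3, carbene complex 10 and one carbonyl ligand of 10. This places all three ring oxygens in one step and leaves the C11–C1' bond untouched, so the hindered C11 never has to be attacked by an aryl nucleophile. The forward reaction must insert the alkyne with its bulky end next to the carbonyl-derived carbon and must incorporate CO before the ring closes.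

**The two fragments.** Alkyne 3 comes from lactol 2 by a one-carbon alkyne homologation of the masked aldehyde, and 2 from 1 by partial reduction. The decalin stereocentres are carried through unchanged. Complex 10 is cut at the carbene carbon into Cr(CO)6 7 and a 2-methoxyvinyl anion (8, through acylate 9), which comes from bromide 6 and hence from enol ether 4.

## Alternatives that were turned down

**Alternative 1:** Rings A and B are built instead of bought. Ring A is the cyclohexenyl thioester A2, the bonds C5–C6 and C9–C10 are cut, ring B is closed later by aldol condensation (C8–C9), and the C10 methyl is carried as a thioester. In the forward key step a copper-catalysed asymmetric conjugate addition of Grignard reagent A3 to A2 sets C5, and the resulting enolate is alkylated at C10 by bromoketone A4 anti to the new chain, giving A1.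
- In favour: the route is convergent, the arene is a simple aromatic, no stoichiometric chromium is needed, and C11 arrives as a ketone. On that last point it is stronger than the chosen route, which must oxidise C11 late (step 9).
- Against: the β-carbon of A2 is flanked by the gem-dimethyl carbon, so the conjugate addition is to a neopentyl, trisubstituted cyclic acceptor, the least reactive class for this catalysis. The alkylation must form a quaternary centre with an α-bromoketone that is itself enolisable. After A1 there follow ketal removal, aldol closure to a tetrasubstituted aroyl alkene, conversion of the thioester into a methyl group at a neopentyl quaternary carbon (about three operations), and a face-selective reduction of that tetrasubstituted alkene to set C8, which is harder than hydrogenating 14. Absolute configuration rests on a catalyst, and the sequence would be several steps longer.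
- In its place the chosen strategy takes C5, C10 and the C8 methyl from 1 and concentrates its risk in one ring-forming step.

**Alternative 2:** The bonds C4–C5 and C9–C10 are cut to give the open-chain farnesyl arene A6. A chiral Brønsted acid protonates the terminal alkene, the chair–chair cation cascade closes rings A and B, and the C8 cation loses a proton to give A5.
- In favour: this is the shortest access to the full carbon skeleton with the arene attached, and both ring-fusion centres form in one step. On step economy up to the bicyclic arene it is clearly stronger.
- Against: the C8 cation has three elimination options (Δ7, Δ8(12), Δ8(9)) and two internal nucleophiles, C6' of the arene (five-membered ring) and the C2' methoxy oxygen (chroman after demethylation), so A5 must win over several competitors. Enantiocontrol of protonation at a remote, unfunctionalised alkene without a terminating nucleophile bound to the acid is the weakest case for such catalysts, and a strong acid also engages the trimethoxyarene. After A5 the C11 oxidation and the C8 reduction are still needed, the latter from a tetrasubstituted alkene.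
- In its place the chosen strategy offers secured absolute configuration and a C8 oxygen that leads to the easily hydrogenated alkene 14.

**Alternative 3:** The bonds C5–C10 and C8–C9 are cut, so both rings come from the acyclic chloroallene A8. An intramolecular [4+2] cycloaddition of the (E,E)-diene across the proximal allene bond C9=C10 leaves the distal bond as the chloroalkene and gives A7.
- In favour: the chloroalkene is present before any ring exists, and its geometry follows from which allene face is attacked (the face bearing chlorine gives E). This addresses the hardest feature of the target more directly than the cation capture of step 11. The C8 methyl follows from the diene geometry, and the endgame is short.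
- Against: the 2π component is an unactivated allene terminus that carries a methyl group and must become a quaternary centre, which calls for forcing thermal conditions. A tetrasubstituted α-aryl chloroallene can ionise, racemise and isomerise to the propargylic chloride under such conditions. Absolute configuration would have to come from the axial chirality of A8, which is hard to install and labile. The trans ring fusion, the C8 configuration and the alkene geometry must all fall right in one transition state. A7 then needs a selective hydrogenation of C6=C7 next to a vinylic chloride.
- In its place the chosen strategy separates these problems: the stereocentres come from 1, and the geometry is addressed in one late, substrate-controlled step.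

Key step: step 5

## Route

**Step 1**
Reactants: 1 (+)-sclareolide
Product: 2 sclareolide lactol (cyclic hemiacetal of 8α-hydroxy-11-formyldrimane; both anomers)
Conditions: i-Bu2AlH (1.1 equiv), CH2Cl2, −78 °C; aq. potassium sodium tartrate
Reagents that add atoms: none
Why: Partial reduction of a γ-lactone by i-Bu2AlH at low temperature stops at the aluminium hemiacetal, which gives the lactol on work-up; no decalin stereocentre is touched and the anomeric mixture is of no consequence.

**Step 2**
Reactants: 2 sclareolide lactol
Product: 3 8α-hydroxy-11-ethynyldrimane (11-ethynyldriman-8α-ol)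
Conditions: dimethyl (1-diazo-2-oxopropyl)phosphonate, K2CO3, MeOH, 0 °C → rt
Reagents that add atoms: dimethyl (1-diazo-2-oxopropyl)phosphonate (Ohira–Bestmann reagent), CC(=O)C(=[N+]=[N-])P(=O)(OC)OC
Why: Ohira–Bestmann (Seyferth–Gilbert) homologation: the lactol reacts through its open hydroxy aldehyde form, and the former lactone carbon ends as the internal alkyne carbon (future C1'); the carbon next to the aldehyde is a methylene, so no stereocentre is at risk, and the tertiary alkoxide has no elimination path.

**Step 3**
Reactants: 4 methyl vinyl ether
Product: 6 (Z)-1-bromo-2-methoxyethene, via 1,2-dibromo-1-methoxyethane 5 (not isolated)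
Conditions: Br2, CH2Cl2, −78 °C; then N,N-diethylaniline, 90–100 °C, distil
Reagents that add atoms: bromine, BrBr
Why: Electrophilic bromine addition to the enol ether, then amine-induced dehydrobromination in which the labile bromide next to oxygen leaves with a C2 hydrogen; the Z alkene should predominate, as with the ethyl homologue, and is distilled from the amine salt.

**Step 4**
Reactants: 6 (Z)-1-bromo-2-methoxyethene; 7 chromium hexacarbonyl Cr(CO)6
Product: 10 pentacarbonyl[(Z)-1,3-dimethoxyprop-2-enylidene]chromium, via (Z)-2-methoxyvinyllithium 8 (not isolated), via lithium acylchromate 9 (not isolated)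
Conditions: t-BuLi (2 equiv), THF, −78 °C; Cr(CO)6, −78 → 0 °C; then Me3OBF4, CH2Cl2/H2O, 0 °C
Reagents that add atoms: trimethyloxonium tetrafluoroborate, C[O+](C)C.F[B-](F)(F)F
Why: Classical Fischer carbene synthesis: bromine–lithium exchange with retention gives the cis-alkoxyvinyllithium, which is stable at −78 °C, it adds to a carbonyl ligand, and the acylate is O-methylated by the hard oxonium salt. The alkene geometry of 10 is immaterial because that carbon becomes aromatic.

**Step 5**
Reactants: 3 8α-hydroxy-11-ethynyldrimane; 10 pentacarbonyl[(Z)-1,3-dimethoxyprop-2-enylidene]chromium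
Product: 12 2-(8α-hydroxydriman-11-yl)-4,6-dimethoxyphenol, via arene tricarbonylchromium complex 11 (not isolated)
Conditions: 10 (1.5 equiv), THF (0.05 M), 55 °C, Ar; then air, Et2O, rt; neutral work-up
Reagents that add atoms: none
Why: This is a Dötz benzannulation of an alkenyl(methoxy)carbene chromium complex with a terminal alkyne, which is also the closest known reaction type. Thermal loss of one CO from 10 opens a site for 3, which inserts into the Cr=C bond with its unsubstituted carbon bonded to the carbene carbon (C5'–C6'); a CO ligand then inserts to give a chromium-bound dienylketene (C1'–C2'). The ring closes by a thermal 6π electrocyclisation of that dienylketene, in which the ketene carbon bonds to the methoxy-bearing vinyl carbon (C2'–C3'); tautomerisation gives the phenol, first as Cr(CO)3 complex 11, from which air releases 12. No stereocentre is formed, and those of 3 are remote from the reacting carbons. The step needs regiocontrol of alkyne insertion, which the size difference between hydrogen and the drimanylmethyl group secures by placing the bulky substituent next to the CO-derived carbon, ortho to the new hydroxyl. It also needs CO insertion to outrun cyclisation without CO; chromium, an ethereal solvent, moderate temperature and low concentration favour the phenol, and a β-methoxy group is a far weaker donor than the amino groups known to suppress CO insertion. The hindered tertiary C8 hydroxyl should be too slow a nucleophile to intercept the ketene, and acid is kept out of the work-up because 12 could close to a chroman at C8.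

**Step 6**
Reactants: 12 2-(8α-hydroxydriman-11-yl)-4,6-dimethoxyphenol
Product: 13 11-(2,3,5-trimethoxyphenyl)driman-8α-ol
Conditions: MeI, K2CO3, acetone, reflux
Reagents that add atoms: iodomethane, CI
Why: Williamson O-methylation of the phenol under carbonate conditions leaves the tertiary alcohol untouched; it removes the oxygen nucleophile that could attack C8 in step 7 and gives the arene its final, oxidatively cleavable substitution.

**Step 7**
Reactants: 13 11-(2,3,5-trimethoxyphenyl)driman-8α-ol
Product: 14 11-(2,3,5-trimethoxyphenyl)drim-8(12)-ene
Conditions: SOCl2, pyridine, CH2Cl2, −78 → 0 °C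
Reagents that add atoms: none
Why: E2 dehydration of the alcohol activated in situ as its chlorosulfite: the equatorial 8α leaving group has no ring hydrogen antiperiplanar to it, only those of the C12 methyl, so the exocyclic alkene 14 should dominate; whatever eliminates toward C7 instead need not be removed, since hydrogenation in step 8 converges on the same product. Pyridine at low temperature avoids a free C8 cation, which C6' of the arene would otherwise capture.

**Step 8**
Reactants: 14 11-(2,3,5-trimethoxyphenyl)drim-8(12)-ene
Product: 15 11-(2,3,5-trimethoxyphenyl)-8αH-drimane (8β-methyl, syn to the C10 methyl)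
Conditions: H2 (1 atm), PtO2, EtOAc, rt
Reagents that add atoms: none
Why: Heterogeneous hydrogenation delivers hydrogen to C8 from the α face, because the β face of the exocyclic alkene is screened by the axial C10 methyl; this sets the 8β-methyl (8αH) centre, the configuration C8 had in 1, and leaves C9 untouched. The arene and its ethers are inert under these conditions.

**Step 9**
Reactants: 15 11-(2,3,5-trimethoxyphenyl)-8αH-drimane
Product: 16 11-(2,3,5-trimethoxyphenyl)-8αH-driman-11-one
Conditions: t-BuOOH (70% aq., 5 equiv), Rh2(cap)4 (1 mol%; cap = caprolactamate), NaHCO3, ClCH2CH2Cl, 40 °C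
Reagents that add atoms: tert-butyl hydroperoxide, CC(C)(C)OO
Why: Radical-chain benzylic C–H oxidation: C11 carries the only benzylic hydrogens of 15 and the aryl ketone is not oxidised further. C9 keeps its equatorial acyl group and becomes trigonal in step 10 in any case.

**Step 10**
Reactants: 16 11-(2,3,5-trimethoxyphenyl)-8αH-driman-11-one
Product: 18 11-(2,3,5-trimethoxyphenyl)-8αH-drim-9(11)-en-11-yl trifluoromethanesulfonate (alkene isomer mixture), via potassium enolate 17 (not isolated)
Conditions: KN(SiMe3)2, THF, −78 → 0 °C; then PhNTf2, 0 °C → rt; filtration through basic alumina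
Reagents that add atoms: N-phenylbis(trifluoromethanesulfonimide), O=S(=O)(N(c1ccccc1)S(=O)(=O)C(F)(F)F)C(F)(F)F
Why: Deprotonation at C9, the only enolisable position, and O-sulfonylation of the enolate (enol triflate formation). Either alkene geometry is acceptable, since both ionise to the same cation in step 11.

**Step 11**
Reactants: 18 11-(2,3,5-trimethoxyphenyl)-8αH-drim-9(11)-en-11-yl trifluoromethanesulfonate
Product: 19 (E)-11-chloro-11-(2,3,5-trimethoxyphenyl)-8αH-drim-9(11)-ene (chlorine on the C8 side)
Conditions: Bu4NCl (5 equiv), 2,6-di-tert-butylpyridine (0.5 equiv), (CF3)2CHOH, 50 °C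
Reagents that add atoms: tetrabutylammonium chloride, CCCC[N+](CCCC)(CCCC)CCCC.[Cl-]
Why: Vinylic SN1 substitution: in the strongly ionising, weakly nucleophilic fluoro alcohol the α-aryl vinyl triflate ionises to a linear aryl-stabilised vinyl cation, relieving the strain of the tetrasubstituted alkene, and chloride captures it. The empty orbital lies in the C8–C9–C10 plane; approach past the equatorial C8–H is open and approach past C1 and the quaternary C10 is blocked, so chlorine should end on the C8 side and the aryl group on the C10 side (E) from either isomer of 18. The vinyl chloride ionises far less readily than the triflate and should persist.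

**Step 12**
Reactants: 19 (E)-11-chloro-11-(2,3,5-trimethoxyphenyl)-8αH-drim-9(11)-ene
Product: 20 2-methoxy-6-[(E)-11-chloro-8αH-drim-9(11)-en-11-yl]-1,4-benzoquinone (CNP0249629.1)
Conditions: (NH4)2Ce(NO3)6 (2.5 equiv), MeCN/H2O (2:1), 0 °C
Reagents that add atoms: water, O
Why: Oxidative demethylation of the para-dimethoxy pair (C2', C5') by tetravalent cerium: two one-electron oxidations, with water attacking the ring carbons and methanol leaving, give the para-quinone and keep the C3' methoxy group. The chloroalkene is twisted out of conjugation and less electron-rich than the ring, so it should survive the short, cold reaction.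

## Compound list

1 | (+)-sclareolide | O=C1C[C@H]2[C@](C)(O1)CC[C@H]3C(C)(C)CCC[C@]23C | starting material
2 | sclareolide lactol (cyclic hemiacetal of 8α-hydroxy-11-formyldrimane, both anomers) | OC1C[C@H]2[C@](C)(O1)CC[C@H]3C(C)(C)CCC[C@]23C | intermediate
3 | 8α-hydroxy-11-ethynyldrimane | C#CC[C@H]1[C@](C)(O)CC[C@H]2C(C)(C)CCC[C@]12C | intermediate
4 | methyl vinyl ether | COC=C | starting material
5 | 1,2-dibromo-1-methoxyethane (not isolated) | COC(Br)CBr | intermediate
6 | (Z)-1-bromo-2-methoxyethene | CO/C=C\Br | intermediate
7 | chromium hexacarbonyl, Cr(CO)6 | O=C=[Cr](=C=O)(=C=O)(=C=O)(=C=O)=C=O | starting material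
8 | (Z)-2-methoxyvinyllithium (not isolated) | CO/C=C\[Li] | intermediate
9 | lithium pentacarbonyl[(Z)-3-methoxy-1-oxidoprop-2-enylidene]chromate (not isolated) | [Li+].CO/C=C\C([O-])=[Cr](=C=O)(=C=O)(=C=O)(=C=O)=C=O | intermediate
10 | pentacarbonyl[(Z)-1,3-dimethoxyprop-2-enylidene]chromium | CO/C=C\C(OC)=[Cr](=C=O)(=C=O)(=C=O)(=C=O)=C=O | intermediate
11 | tricarbonyl(η6-arene)chromium complex of 12 (not isolated; written as arene plus Cr(CO)3 fragment) | COc1cc(OC)c(O)c(C[C@H]2[C@](C)(O)CC[C@H]3C(C)(C)CCC[C@]23C)c1.O=C=[Cr](=C=O)=C=O | intermediate
12 | 2-(8α-hydroxydriman-11-yl)-4,6-dimethoxyphenol | COc1cc(OC)c(O)c(C[C@H]2[C@](C)(O)CC[C@H]3C(C)(C)CCC[C@]23C)c1 | intermediate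
13 | 11-(2,3,5-trimethoxyphenyl)driman-8α-ol | COc1cc(OC)c(OC)c(C[C@H]2[C@](C)(O)CC[C@H]3C(C)(C)CCC[C@]23C)c1 | intermediate
14 | 11-(2,3,5-trimethoxyphenyl)drim-8(12)-ene | COc1cc(OC)c(OC)c(C[C@H]2C(=C)CC[C@H]3C(C)(C)CCC[C@]23C)c1 | intermediate
15 | 11-(2,3,5-trimethoxyphenyl)-8αH-drimane (8β-methyl) | COc1cc(OC)c(OC)c(C[C@H]2[C@@H](C)CC[C@H]3C(C)(C)CCC[C@]23C)c1 | intermediate
16 | 11-(2,3,5-trimethoxyphenyl)-8αH-driman-11-one | COc1cc(OC)c(OC)c(C(=O)[C@H]2[C@@H](C)CC[C@H]3C(C)(C)CCC[C@]23C)c1 | intermediate
17 | potassium enolate of 16 (not isolated) | COc1cc(OC)c(OC)c(C([O-])=C2[C@@H](C)CC[C@H]3C(C)(C)CCC[C@]23C)c1.[K+] | intermediate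
18 | 11-(2,3,5-trimethoxyphenyl)-8αH-drim-9(11)-en-11-yl trifluoromethanesulfonate (alkene isomer mixture) | COc1cc(OC)c(OC)c(C(OS(=O)(=O)C(F)(F)F)=C2[C@@H](C)CC[C@H]3C(C)(C)CCC[C@]23C)c1 | intermediate
19 | (E)-11-chloro-11-(2,3,5-trimethoxyphenyl)-8αH-drim-9(11)-ene | COc1cc(OC)c(OC)c(/C(Cl)=C2/[C@@H](C)CC[C@H]3C(C)(C)CCC[C@]23C)c1 | intermediate
20 | 2-methoxy-6-[(E)-11-chloro-8αH-drim-9(11)-en-11-yl]-1,4-benzoquinone (CNP0249629.1) | COC1=CC(=O)C=C(/C(Cl)=C2/[C@@H](C)CC[C@H]3C(C)(C)CCC[C@]23C)C1=O | target

## Step count and least certain steps

Total: 12 steps. Longest linear sequence: 10 steps (steps 1, 2 and 5 to 12 from sclareolide; the branch from methyl vinyl ether through steps 3 and 4 into steps 5 to 12 is equally long).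

**Step 5 (key step).** Three processes could defeat it. After alkyne insertion the donor methoxy group on the vinyl carbon may slow CO insertion, so that cyclisation without CO or a second alkyne insertion takes over. The C8 hydroxyl may add to the ketene (lactonisation) before the electrocyclisation. Complex 10 may decompose thermally before it loses CO. The fallback removes the donor from the carbene and adds the C3' oxygen afterwards; it sets out from 3 and 7 and rejoins at 13. Vinylmagnesium bromide is added to 7 and the acylate is methylated with Me3OBF4 to give pentacarbonyl(1-methoxyprop-2-enylidene)chromium F1, which is used at once. Its benzannulation with 3 should give 2-(8α-hydroxydriman-11-yl)-4-methoxyphenol F2. Ortho-formylation at the one free ortho position (MgCl2, Et3N, paraformaldehyde, MeCN) would give 2-hydroxy-3-(8α-hydroxydriman-11-yl)-5-methoxybenzaldehyde F3. Dakin oxidation (H2O2, NaOH) would give 3-(8α-hydroxydriman-11-yl)-5-methoxybenzene-1,2-diol F4, and double O-methylation (MeI, K2CO3) returns to 13. The same fallback serves if 10 proves too labile to prepare.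

**Step 11.** The aryl group is only a moderate donor (its ortho methoxy is flanked, and the other two are meta), so ionisation may be slow; sulfur–oxygen cleavage, solvent capture and hydrolysis back to 16 then compete. Capture from the C10 side may also not be fully suppressed, and an intramolecular hydride shift to the cation is conceivable if chloride is too dilute. The fallback changes the mechanism; it sets out from 16 and rejoins at 19. Deoxychlorination of the ketone with (PhO)3P/Cl2 and Et3N in CH2Cl2, through an α-chlorocarbenium ion and proton loss from C9, would give 19 together with (Z)-11-chloro-11-(2,3,5-trimethoxyphenyl)-8αH-drim-9(11)-ene F5. The isomers are separated, and F5 is re-equilibrated by sensitised irradiation and recycled.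

**Step 9.** The hydroperoxide system may oxidise the electron-rich ring or a tertiary C–H bond instead of C11, or stall at the hindered methylene. The fallback is a two-electron sequence from 15 to 16. DDQ in dioxane dehydrogenates 15 by benzylic hydride abstraction and loss of the C9 proton to (E)-11-(2,3,5-trimethoxyphenyl)-8αH-drim-9(11)-ene F6. Hydroboration with BH3·THF places boron on the less substituted C11 and hydrogen on C9 from the α face, and NaOH/H2O2 gives 11-(2,3,5-trimethoxyphenyl)-8αH-driman-11-ol F7; the C9 configuration is of no consequence, because C9 becomes trigonal in step 10. Dess–Martin periodinane oxidises F7 to 16.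

**Step 12.** Oxidation may take place across the ortho pair (C2', C3') instead of the para pair, or the one-electron oxidant may attack the styrene-type chloroalkene. The fallback avoids a chemical oxidant and runs from 19 to 20. Anodic oxidation of 19 (Pt anode, KOH, MeOH, 0 °C) would give the quinone bis(dimethyl ketal) (E)-11-chloro-11-(3,3,5,6,6-pentamethoxycyclohexa-1,4-dien-1-yl)-8αH-drim-9(11)-ene F8, and brief hydrolysis in aqueous acetic acid gives 20.

## Further compounds

F1 | step 5 | pentacarbonyl(1-methoxyprop-2-enylidene)chromium | C=CC(OC)=[Cr](=C=O)(=C=O)(=C=O)(=C=O)=C=O
F2 | step 5 | 2-(8α-hydroxydriman-11-yl)-4-methoxyphenol | COc1ccc(O)c(C[C@H]2[C@](C)(O)CC[C@H]3C(C)(C)CCC[C@]23C)c1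
F3 | step 5 | 2-hydroxy-3-(8α-hydroxydriman-11-yl)-5-methoxybenzaldehyde | COc1cc(C=O)c(O)c(C[C@H]2[C@](C)(O)CC[C@H]3C(C)(C)CCC[C@]23C)c1
F4 | step 5 | 3-(8α-hydroxydriman-11-yl)-5-methoxybenzene-1,2-diol | COc1cc(O)c(O)c(C[C@H]2[C@](C)(O)CC[C@H]3C(C)(C)CCC[C@]23C)c1
F5 | step 11 | (Z)-11-chloro-11-(2,3,5-trimethoxyphenyl)-8αH-drim-9(11)-ene | COc1cc(OC)c(OC)c(/C(Cl)=C2\[C@@H](C)CC[C@H]3C(C)(C)CCC[C@]23C)c1
F6 | step 9 | (E)-11-(2,3,5-trimethoxyphenyl)-8αH-drim-9(11)-ene | COc1cc(OC)c(OC)c(/C=C2\[C@@H](C)CC[C@H]3C(C)(C)CCC[C@]23C)c1
F7 | step 9 | 11-(2,3,5-trimethoxyphenyl)-8αH-driman-11-ol (C11 epimers) | COc1cc(OC)c(OC)c(C(O)[C@H]2[C@@H](C)CC[C@H]3C(C)(C)CCC[C@]23C)c1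
F8 | step 12 | (E)-11-chloro-11-(3,3,5,6,6-pentamethoxycyclohexa-1,4-dien-1-yl)-8αH-drim-9(11)-ene | COC1=CC(OC)(OC)C=C(/C(Cl)=C2/[C@@H](C)CC[C@H]3C(C)(C)CCC[C@]23C)C1(OC)OC
A1 | alternative 1 | S-ethyl (1,2-trans)-1-[2-oxo-2-(2,3,5-trimethoxyphenyl)ethyl]-3,3-dimethyl-2-[2-(2-methyl-1,3-dioxolan-2-yl)ethyl]cyclohexane-1-carbothioate | CCSC(=O)[C@]1(CC(=O)c2cc(OC)cc(OC)c2OC)CCCC(C)(C)[C@@H]1CCC2(C)OCCO2
A2 | alternative 1 | S-ethyl 3,3-dimethylcyclohex-1-ene-1-carbothioate | CCSC(=O)C1=CC(C)(C)CCC1
A3 | alternative 1 | [2-(2-methyl-1,3-dioxolan-2-yl)ethyl]magnesium bromide | CC1(CC[Mg]Br)OCCO1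
A4 | alternative 1 | 2-bromo-1-(2,3,5-trimethoxyphenyl)ethan-1-one | COc1cc(OC)c(OC)c(C(=O)CBr)c1
A5 | alternative 2 | 11-(2,3,5-trimethoxyphenyl)drim-8-ene | COc1cc(OC)cc(CC2=C(C)CC[C@H]3C(C)(C)CCC[C@]23C)c1OC
A6 | alternative 2 | 1-[(2E,6E)-farnesyl]-2,3,5-trimethoxybenzene | COc1cc(OC)cc(C/C=C(\C)CC/C=C(\C)CCC=C(C)C)c1OC
A7 | alternative 3 | (E)-11-chloro-11-(2,3,5-trimethoxyphenyl)-8αH-drima-6,9(11)-diene | COc1cc(OC)cc(/C(Cl)=C2/[C@@H](C)C=C[C@H]3C(C)(C)CCC[C@]23C)c1OC
A8 | alternative 3 | (8E,10E)-1-chloro-3,7,7-trimethyl-1-(2,3,5-trimethoxyphenyl)dodeca-1,2,8,10-tetraene | COc1cc(OC)cc(C(Cl)=C=C(C)CCCC(C)(C)/C=C/C=C/C)c1OC
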